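**Plan**
- **Numbering and enabling feature.** Tetrahydrofuran: O1, C2 (ring B), C3 (bears C9H2OH), C4 (tertiary carbinol, bears benzylic C7 of ring A), C5. Chain on the ring B oxygen: C7'' (ring C), C8'', C9''. C7 and C9 stand cis on the neighbouring atoms C4 and C3. C7 can therefore be tied to the C9 oxygen in a cis-fused 1-hydroxy-3,7-dioxabicyclo[3.3.0]octane, and C4–OH reads as a former ketone whose oxygen can reach a C7–H.
- **Cuts (retrosynthetic order).** Ring C O–benzyl; C7–H back to C7–O(C9); C4–C7; O1–C5; C4–C5; C2–C3; ring B–CHO; C7''–C8''; ring B O–CH2.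
- **Forward order.** A glycolate aldol joins rings B and C, followed by the silylene ring and formylation. An anti aldol then joins this aldehyde to the ring A ether imide. The diazoketone and O–H insertion close the tetrahydrofuranone. Light closes the second ring, hydride reopens it at C7–O, and debenzylation finishes.
- **Stereochemistry.** C7''/C8'' come from a boron syn aldol and C2/C3 from a MgCl2-catalysed anti aldol, both on (S)-4-benzyloxazolidinone. C4 comes from the C3–C9–O tether, because only cis fusion is possible. C7 is transient.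

Key step: step 18

Abbreviations in names:
- BC-aryl = 4-{[(4R,5R)-4-[4-(benzyloxy)-3-methoxyphenyl]-2,2-di-tert-butyl-1,3,2-dioxasilinan-5-yl]oxy}-3-methoxyphenyl
- A-benzyl = 3-methoxy-4-(triisopropylsilyloxy)benzyl

Assumption: the MgCl2-catalysed anti aldol is taken to react on the enolate face exposed in the Mg-chelated (Z)-enolate, the same face as in enolate alkylation. If the opposite sense were found, the (R)-auxiliary would be used in that branch.

Step 1
Reactants: 1 4-bromo-2-methoxyphenol; 2 bromoacetic acid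
Product: 3 (4-bromo-2-methoxyphenoxy)acetic acid
Conditions: NaOH, H2O, reflux; then HCl
Reagents that add atoms: none
Why: Williamson ether synthesis, in which the phenoxide displaces bromide from bromoacetate, is the classical entry to aryloxyacetic acids, and the bromine masks the later ring B aldehyde.

Step 2
Reactants: 3 (4-bromo-2-methoxyphenoxy)acetic acid; 4 (S)-4-benzyl-1,3-oxazolidin-2-one
Product: 6 (S)-4-benzyl-3-[(4-bromo-2-methoxyphenoxy)acetyl]-1,3-oxazolidin-2-one, via mixed pivalic anhydride 5 (not isolated)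
Conditions: PivCl, Et3N, THF, −20 °C; then LiCl, 4, to 23 °C
Reagents that add atoms: pivaloyl chloride, CC(C)(C)C(=O)Cl (acyl group held only by 5)
Why: N-acylation of the oxazolidinone through the mixed anhydride with LiCl/Et3N is a standard one-flask method that needs no strong base.

Step 3
Reactants: 6 (S)-4-benzyl-3-[(4-bromo-2-methoxyphenoxy)acetyl]-1,3-oxazolidin-2-one; 7 4-(benzyloxy)-3-methoxybenzaldehyde
Product: 9 (S)-4-benzyl-3-[(2S,3R)-3-[4-(benzyloxy)-3-methoxyphenyl]-2-(4-bromo-2-methoxyphenoxy)-3-hydroxypropanoyl]-1,3-oxazolidin-2-one, via (Z)-dibutylboron enolate 8 (not isolated)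
Conditions: Bu2BOTf, Et3N, CH2Cl2, 0 °C; 7, −78 to 0 °C; pH 7 buffer, MeOH, H2O2
Reagents that add atoms: dibutylboron triflate, CCCCB(CCCC)OS(=O)(=O)C(F)(F)F (boryl group held only by 8)
Why: In the Evans boron glycolate syn aldol the (Z)-enolate reacts through a Zimmerman–Traxler chair on the face away from the auxiliary benzyl group, which forms C7''–C8'' and sets both centres as the threo pair of the target.

Step 4
Reactants: 9 syn aldol imide
Product: 10 (1R,2R)-1-[4-(benzyloxy)-3-methoxyphenyl]-2-(4-bromo-2-methoxyphenoxy)propane-1,3-diol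
Conditions: LiBH4, MeOH (1 equiv), THF, 0 °C
Reagents that add atoms: none
Why: Reductive removal of the auxiliary with LiBH4 converts the imide carbonyl into C9''H2OH without touching the stereocentres, the aryl bromide or the benzyl ether.

Step 5
Reactants: 10 the 1,3-diol
Product: 11 (4R,5R)-4-[4-(benzyloxy)-3-methoxyphenyl]-5-(4-bromo-2-methoxyphenoxy)-2,2-di-tert-butyl-1,3,2-dioxasilinane
Conditions: t-Bu2Si(OTf)2, 2,6-lutidine, CH2Cl2, 0 °C
Reagents that add atoms: di-tert-butylsilyl bis(trifluoromethanesulfonate), CC(C)(C)[Si](OS(=O)(=O)C(F)(F)F)(OS(=O)(=O)C(F)(F)F)C(C)(C)C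
Why: Silylene protection of a 1,3-diol gives a six-membered ring that resists organolithiums, mild acid and mild base and falls to fluoride, so no acid is needed near the acid-sensitive target.

Step 6
Reactants: 11 the silylene bromide
Product: 13 4-{[(4R,5R)-4-[4-(benzyloxy)-3-methoxyphenyl]-2,2-di-tert-butyl-1,3,2-dioxasilinan-5-yl]oxy}-3-methoxybenzaldehyde (BC-aryl–CHO), via aryllithium 12 (not isolated)
Conditions: n-BuLi, THF, −78 °C; DMF, −78 to 0 °C; H2O
Reagents that add atoms: N,N-dimethylformamide, CN(C)C=O; n-butyllithium, [Li]CCCC (lithium held only by 12)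
Why: Bromine–lithium exchange followed by Bouveault-type formylation with DMF is faster at −78 °C than any deprotonation or attack on the hindered silylene.

Step 7
Reactants: 14 vanillin
Product: 15 3-methoxy-4-(triisopropylsilyloxy)benzaldehyde
Conditions: TIPSCl, imidazole, DMF, 23 °C
Reagents that add atoms: chlorotriisopropylsilane, CC(C)[Si](Cl)(C(C)C)C(C)C
Why: Standard phenol silylation is used, and TIPS is chosen over smaller silyl groups because it has to survive alkoxide, LiOH and LiOOH yet leave with fluoride.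

Step 8
Reactants: 15 the silylated aldehyde
Product: 16 [3-methoxy-4-(triisopropylsilyloxy)phenyl]methanol (A-benzyl alcohol)
Conditions: NaBH4, MeOH, 0 °C
Reagents that add atoms: none
Why: Borohydride reduction of an aromatic aldehyde is fast and leaves the aryl silyl ether intact.

Step 9
Reactants: 16 A-benzyl alcohol; 17 methyl acrylate
Product: 18 methyl 3-(A-benzyloxy)propanoate
Conditions: NaH (0.1 equiv), THF, 0 to 23 °C
Reagents that add atoms: none
Why: In this base-catalysed oxa-Michael addition a catalytic amount of the benzylic alkoxide adds to the acrylate and the ester enolate is reprotonated by more alcohol, while the bulk of TIPS should suppress oxygen-to-oxygen silyl transfer.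

Step 10
Reactants: 18 the methyl ester
Product: 19 3-(A-benzyloxy)propanoic acid
Conditions: LiOH, THF–H2O, 0 to 23 °C; then cold 1 M HCl to pH 4
Reagents that add atoms: lithium hydroxide, [Li+].[OH-]
Why: Saponification of an unhindered methyl ester is mild enough for the aryl TIPS ether and the β-alkoxy ester, and no strong acid meets the acid-labile electron-rich benzyl ether.

Step 11
Reactants: 19 3-(A-benzyloxy)propanoic acid; 4 (S)-4-benzyl-1,3-oxazolidin-2-one
Product: 21 (S)-4-benzyl-3-[3-(A-benzyloxy)propanoyl]-1,3-oxazolidin-2-one, via mixed pivalic anhydride 20 (not isolated)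
Conditions: PivCl, Et3N, THF, −20 °C; then LiCl, 4, to 23 °C
Reagents that add atoms: pivaloyl chloride, CC(C)(C)C(=O)Cl (acyl group held only by 20)
Why: This is the same mixed-anhydride N-acylation as in step 2, run under weakly basic conditions that do not provoke β-elimination.

Step 12
Reactants: 21 the ring A imide; 13 BC-aryl–CHO
Product: 23 (S)-4-benzyl-3-[(2R,3S)-2-[(A-benzyloxy)methyl]-3-(BC-aryl)-3-hydroxypropanoyl]-1,3-oxazolidin-2-one, via trimethylsilyl ether 22 (not isolated)
Conditions: MgCl2 (20 mol %), Et3N, TMSCl, EtOAc, 23 °C; then PPTS, MeOH, 0 °C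
Reagents that add atoms: chlorotrimethylsilane, C[Si](C)(C)Cl (silyl group held only by 22)
Why: In the MgCl2-catalysed Evans anti aldol, soft enolisation of the Mg-chelated imide, addition to the non-enolisable electron-rich aromatic aldehyde on the face away from the auxiliary benzyl group and silyl trapping of the aldolate form C2–C3 and set C3 (R) and C2 (S) in the anti relationship, which becomes 2,3-trans in the ring.

Step 13
Reactants: 23 the anti aldol
Product: 24 triethylsilyl ether of 23 at the C2 oxygen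
Conditions: TESOTf, 2,6-lutidine, CH2Cl2, −78 °C
Reagents that add atoms: triethylsilyl triflate, CC[Si](CC)(CC)OS(=O)(=O)C(F)(F)F
Why: Buffered silylation blocks retro-aldol and lactonisation during carboxyl activation, and TES can later be removed by mild acid beside aryl-OTIPS and the silylene.

Step 14
Reactants: 24 the TES-protected imide
Product: 26 (2R,3S)-2-[(A-benzyloxy)methyl]-3-(BC-aryl)-3-(triethylsilyloxy)propanoic acid, via peroxy acid 25 (not isolated)
Conditions: LiOH, H2O2, THF–H2O, 0 °C; Na2SO3; cold 1 M HCl to pH 4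
Reagents that add atoms: hydrogen peroxide, OO
Why: Hydroperoxide cleaves the hindered imide selectively at the exocyclic carbonyl at 0 °C without epimerising C3, and sulfite reduces the peroxy acid.

Step 15
Reactants: 26 the acid
Product: 28 (3R,4S)-3-[(A-benzyloxy)methyl]-4-(BC-aryl)-1-diazo-4-(triethylsilyloxy)butan-2-one, via mixed carbonic anhydride 27 (not isolated)
Conditions: i-BuOCOCl, N-methylmorpholine, THF, −20 °C; CH2N2, Et2O, 0 °C
Reagents that add atoms: diazomethane, C=[N+]=[N-]; isobutyl chloroformate, CC(C)COC(=O)Cl (held only by 27)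
Why: Acylation of diazomethane, the first stage of the Arndt–Eistert sequence, forms C4–C5 under neutral conditions that leave every protecting group and C3 untouched.

Step 16
Reactants: 28 the silylated diazoketone
Product: 29 (3R,4S)-3-[(A-benzyloxy)methyl]-4-(BC-aryl)-1-diazo-4-hydroxybutan-2-one
Conditions: PPTS, MeOH, 0 to 23 °C
Reagents that add atoms: none
Why: Mild acid methanolysis removes the secondary TES ether much faster than it affects the aryl TIPS ether, the silylene or the electron-rich benzyl ether, and the acid is too weak to protonate the diazoketone.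

Step 17
Reactants: 29 the hydroxy diazoketone
Product: 30 (2S,3R)-3-[(A-benzyloxy)methyl]-2-(BC-aryl)tetrahydrofuran-4-one (systematically the (4R,5S)-oxolan-3-one)
Conditions: Rh2(OAc)4 (1 mol %), CH2Cl2, 23 °C, slow addition of 29
Reagents that add atoms: none
Why: In this dirhodium carbenoid O–H insertion the carbenoid at C5 is captured by the C2 hydroxyl through a five-membered oxonium ylide and a fast proton shift, a neutral closure of O1–C5 that keeps C2 and C3 and should outrun ylide formation at the C9 ether oxygen (Stevens shift) and Buchner attack on ring B because only the hydroxyl path ends irreversibly at once.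

Step 18
Reactants: 30 the tetrahydrofuran-4-one
Product: 31 (1S,2R,5R,6S)-6-(BC-aryl)-2-[3-methoxy-4-(triisopropylsilyloxy)phenyl]-3,7-dioxabicyclo[3.3.0]octan-1-ol (drawn with ring A on the convex face)
Conditions: hν (medium-pressure Hg lamp, Pyrex, λ > 300 nm), degassed benzene (5 mM), 20 °C
Reagents that add atoms: none
Why: n→π* excitation makes the C4 carbonyl oxygen radical-like, and it removes the benzylic, α-oxygenated C7–H through a seven-membered array, because the only γ-hydrogen (C2–H, counted through O1) belongs to the same ring and cannot reach that oxygen; the C4/C7 1,5-biradical then couples. This is the Norrish–Yang photocyclisation of β-alkoxy ketones to 3-hydroxytetrahydrofurans, a reaction type already applied to 3-(arylmethoxymethyl)tetrahydrofuran-4-ones to reach bridgehead-hydroxylated furofuran lignans. The new ring (C4–C7–O–C9–C3) closes by radical–radical recombination to a five-membered ring across the three-atom C3–C9–O tether. C4 is fixed by that tether: a bicyclo[3.3.0]octane can only be cis-fused, so C7 must bond to the C4 face that carries C9, and the hydroxyl ends up trans to C9, the outcome an external benzyl nucleophile would not give. C7 should place ring A on the convex face for steric reasons, but either C7 epimer serves because this centre becomes CH2 in step 19. The step needs hydrogen abstraction to outrun α-cleavage and needs the light to reach only the ketone, which the weak, doubly activated C7–H bond, the Pyrex cut-off beyond the guaiacyl absorption and high dilution in degassed benzene are meant to secure.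

Step 19
Reactants: 31 the bridgehead-hydroxy furofuran
Product: 34 ring C O-benzyl ether of the target, via free-phenol furofuran 32 (not isolated), via p-quinone methide 33 (not isolated)
Conditions: TBAF (6 equiv), NaBH4 (10 equiv), DMSO, 23 °C then 85 °C
Reagents that add atoms: none
Why: Proposed new method: fluoride removes the ring A silyl ether and the silylene, the naked phenoxide of 32 pushes out the C7–O bond of the strained bicycle as the C9 alkoxide to give quinone methide 33, and borohydride adds irreversibly to C7 (1,6-addition) whereas re-closure is only reversible; rings B and C carry etherified para oxygens and cannot ionise in this way, so C2–O1 and the ring C benzylic C–O bond stay; the closest known reaction types are the fluoride-triggered 1,6-elimination used to cleave 4-silyloxybenzyl ether protecting groups at about 90 °C and the borohydride reduction of p-quinone methides generated from 4-hydroxybenzyl alcohols, neither yet shown on a cyclic furofuran ether.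

Step 20
Reactants: 34 the O-benzyl ether
Product: 35 the target, (2S,3R,4S)-tetrahydrofuran with (7''R,8''R) side chain
Conditions: H2 (1 atm), 10% Pd/C, EtOAc–EtOH, 23 °C
Reagents that add atoms: none
Why: Catalytic hydrogenolysis of an aryl benzyl ether under neutral conditions is much faster than cleavage of the C2–O1 bond of a 2-aryltetrahydrofuran or of a free benzylic alcohol, so stopping after uptake of one equivalent of H2 should deliver the target.

**Compound list**
1 | 4-bromo-2-methoxyphenol | COc1cc(Br)ccc1O | starting material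
2 | bromoacetic acid | OC(=O)CBr | starting material
3 | (4-bromo-2-methoxyphenoxy)acetic acid | COc1cc(Br)ccc1OCC(=O)O | intermediate
4 | (S)-4-benzyl-1,3-oxazolidin-2-one | O=C1N[C@@H](Cc2ccccc2)CO1 | starting material
5 | mixed pivalic anhydride of 3 | COc1cc(Br)ccc1OCC(=O)OC(=O)C(C)(C)C | intermediate
6 | (S)-4-benzyl-3-[(4-bromo-2-methoxyphenoxy)acetyl]-1,3-oxazolidin-2-one | COc1cc(Br)ccc1OCC(=O)N1[C@@H](Cc2ccccc2)COC1=O | intermediate
7 | 4-(benzyloxy)-3-methoxybenzaldehyde | COc1cc(C=O)ccc1OCc1ccccc1 | starting material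
8 | (Z)-dibutylboron enolate of 6 | CCCCB(CCCC)O/C(=C\Oc1ccc(Br)cc1OC)N1[C@@H](Cc2ccccc2)COC1=O | intermediate
9 | (2S,3R) syn glycolate aldol imide | COc1cc(Br)ccc1O[C@H](C(=O)N1[C@@H](Cc2ccccc2)COC1=O)[C@H](O)c1ccc(OCc2ccccc2)c(OC)c1 | intermediate
10 | (1R,2R)-1-[4-(benzyloxy)-3-methoxyphenyl]-2-(4-bromo-2-methoxyphenoxy)propane-1,3-diol | COc1cc(Br)ccc1O[C@H](CO)[C@H](O)c1ccc(OCc2ccccc2)c(OC)c1 | intermediate
11 | (4R,5R)-4-[4-(benzyloxy)-3-methoxyphenyl]-5-(4-bromo-2-methoxyphenoxy)-2,2-di-tert-butyl-1,3,2-dioxasilinane | COc1cc(Br)ccc1O[C@@H]2CO[Si](C(C)(C)C)(C(C)(C)C)O[C@@H]2c3ccc(OCc4ccccc4)c(OC)c3 | intermediate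
12 | aryllithium from 11 | COc1cc([Li])ccc1O[C@@H]2CO[Si](C(C)(C)C)(C(C)(C)C)O[C@@H]2c3ccc(OCc4ccccc4)c(OC)c3 | intermediate
13 | BC-aryl–CHO | COc1cc(C=O)ccc1O[C@@H]2CO[Si](C(C)(C)C)(C(C)(C)C)O[C@@H]2c3ccc(OCc4ccccc4)c(OC)c3 | intermediate
14 | vanillin | COc1cc(C=O)ccc1O | starting material
15 | 3-methoxy-4-(triisopropylsilyloxy)benzaldehyde | COc1cc(C=O)ccc1O[Si](C(C)C)(C(C)C)C(C)C | intermediate
16 | [3-methoxy-4-(triisopropylsilyloxy)phenyl]methanol | COc1cc(CO)ccc1O[Si](C(C)C)(C(C)C)C(C)C | intermediate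
17 | methyl acrylate | C=CC(=O)OC | starting material
18 | methyl 3-(A-benzyloxy)propanoate | COC(=O)CCOCc1ccc(O[Si](C(C)C)(C(C)C)C(C)C)c(OC)c1 | intermediate
19 | 3-(A-benzyloxy)propanoic acid | OC(=O)CCOCc1ccc(O[Si](C(C)C)(C(C)C)C(C)C)c(OC)c1 | intermediate
20 | mixed pivalic anhydride of 19 | CC(C)(C)C(=O)OC(=O)CCOCc1ccc(O[Si](C(C)C)(C(C)C)C(C)C)c(OC)c1 | intermediate
21 | (S)-4-benzyl-3-[3-(A-benzyloxy)propanoyl]-1,3-oxazolidin-2-one | O=C(CCOCc1ccc(O[Si](C(C)C)(C(C)C)C(C)C)c(OC)c1)N1[C@@H](Cc2ccccc2)COC1=O | intermediate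
22 | trimethylsilyl ether of 23 | C[Si](C)(C)O[C@H](c3ccc(O[C@@H]4CO[Si](C(C)(C)C)(C(C)(C)C)O[C@@H]4c5ccc(OCc6ccccc6)c(OC)c5)c(OC)c3)[C@H](C(=O)N7[C@@H](Cc8ccccc8)COC7=O)COCc1ccc(O[Si](C(C)C)(C(C)C)C(C)C)c(OC)c1 | intermediate
23 | (2R,3S) anti aldol imide | O[C@H](c3ccc(O[C@@H]4CO[Si](C(C)(C)C)(C(C)(C)C)O[C@@H]4c5ccc(OCc6ccccc6)c(OC)c5)c(OC)c3)[C@H](C(=O)N7[C@@H](Cc8ccccc8)COC7=O)COCc1ccc(O[Si](C(C)C)(C(C)C)C(C)C)c(OC)c1 | intermediate
24 | triethylsilyl ether of 23 | CC[Si](CC)(CC)O[C@H](c3ccc(O[C@@H]4CO[Si](C(C)(C)C)(C(C)(C)C)O[C@@H]4c5ccc(OCc6ccccc6)c(OC)c5)c(OC)c3)[C@H](C(=O)N7[C@@H](Cc8ccccc8)COC7=O)COCc1ccc(O[Si](C(C)C)(C(C)C)C(C)C)c(OC)c1 | intermediate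
25 | peroxy acid corresponding to 26 | CC[Si](CC)(CC)O[C@H](c3ccc(O[C@@H]4CO[Si](C(C)(C)C)(C(C)(C)C)O[C@@H]4c5ccc(OCc6ccccc6)c(OC)c5)c(OC)c3)[C@H](C(=O)OO)COCc1ccc(O[Si](C(C)C)(C(C)C)C(C)C)c(OC)c1 | intermediate
26 | (2R,3S)-2-[(A-benzyloxy)methyl]-3-(BC-aryl)-3-(triethylsilyloxy)propanoic acid | CC[Si](CC)(CC)O[C@H](c3ccc(O[C@@H]4CO[Si](C(C)(C)C)(C(C)(C)C)O[C@@H]4c5ccc(OCc6ccccc6)c(OC)c5)c(OC)c3)[C@H](C(=O)O)COCc1ccc(O[Si](C(C)C)(C(C)C)C(C)C)c(OC)c1 | intermediate
27 | mixed isobutyl carbonic anhydride of 26 | CC[Si](CC)(CC)O[C@H](c3ccc(O[C@@H]4CO[Si](C(C)(C)C)(C(C)(C)C)O[C@@H]4c5ccc(OCc6ccccc6)c(OC)c5)c(OC)c3)[C@H](C(=O)OC(=O)OCC(C)C)COCc1ccc(O[Si](C(C)C)(C(C)C)C(C)C)c(OC)c1 | intermediate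
28 | (3R,4S) TES-protected diazoketone | CC[Si](CC)(CC)O[C@H](c3ccc(O[C@@H]4CO[Si](C(C)(C)C)(C(C)(C)C)O[C@@H]4c5ccc(OCc6ccccc6)c(OC)c5)c(OC)c3)[C@H](C(=O)C=[N+]=[N-])COCc1ccc(O[Si](C(C)C)(C(C)C)C(C)C)c(OC)c1 | intermediate
29 | (3R,4S) hydroxy diazoketone | O[C@H](c3ccc(O[C@@H]4CO[Si](C(C)(C)C)(C(C)(C)C)O[C@@H]4c5ccc(OCc6ccccc6)c(OC)c5)c(OC)c3)[C@H](C(=O)C=[N+]=[N-])COCc1ccc(O[Si](C(C)C)(C(C)C)C(C)C)c(OC)c1 | intermediate
30 | (2S,3R)-3-[(A-benzyloxy)methyl]-2-(BC-aryl)tetrahydrofuran-4-one | O=C2CO[C@H](c3ccc(O[C@@H]4CO[Si](C(C)(C)C)(C(C)(C)C)O[C@@H]4c5ccc(OCc6ccccc6)c(OC)c5)c(OC)c3)[C@H]2COCc1ccc(O[Si](C(C)C)(C(C)C)C(C)C)c(OC)c1 | intermediate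
31 | (1S,2R,5R,6S) bridgehead-hydroxy furofuran | COc1cc([C@@H]8[C@@]2(O)CO[C@H](c3ccc(O[C@@H]4CO[Si](C(C)(C)C)(C(C)(C)C)O[C@@H]4c5ccc(OCc6ccccc6)c(OC)c5)c(OC)c3)[C@H]2CO8)ccc1O[Si](C(C)C)(C(C)C)C(C)C | intermediate
32 | fully desilylated furofuran with free ring A phenol | COc1cc([C@@H]8[C@@]2(O)CO[C@H](c3ccc(O[C@H](CO)[C@H](O)c5ccc(OCc6ccccc6)c(OC)c5)c(OC)c3)[C@H]2CO8)ccc1O | intermediate
33 | ring A p-quinone methide with free C9H2OH | COC1=CC(=C[C@@]2(O)CO[C@H](c3ccc(O[C@H](CO)[C@H](O)c5ccc(OCc6ccccc6)c(OC)c5)c(OC)c3)[C@H]2CO)C=CC1=O | intermediate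
34 | ring C O-benzyl ether of the target | COc1cc(C[C@@]2(O)CO[C@H](c3ccc(O[C@H](CO)[C@H](O)c4ccc(OCc5ccccc5)c(OC)c4)c(OC)c3)[C@H]2CO)ccc1O | intermediate
35 | CNP0391650.2 | COc1cc(C[C@@]2(O)CO[C@H](c3ccc(O[C@H](CO)[C@H](O)c4ccc(O)c(OC)c4)c(OC)c3)[C@H]2CO)ccc1O | target

**Step count:** 20 steps in total. The longest linear sequence is 15 steps (steps 1–6, then 12–20).

**Steps most likely to fail**

**Step 19.**
- *What may go wrong:* the phenoxide may not expel the C9 alkoxide below the temperature at which borohydride and substrate decay, or re-closure of the opened quinone methide may outrun hydride capture.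
- *Fallback, from 32 back to 34:* the fallback exchanges the poor alkoxide leaving group for acetate, using known reactions only. It sets out from 32, isolated by stopping step 19 after the desilylation at 23 °C.
  - DDQ (1 equiv, CH2Cl2–H2O, 0 °C) effects the known oxidative cleavage of a 4-hydroxybenzyl ether at the only phenolic benzylic position. This should give the ring-opened vanilloyl ketone F1 with free C9H2OH.
  - NaBH4 in MeOH should give the C7 carbinol F2 as an epimer mixture.
  - Ac2O in pyridine should give the pentaacetate F3, with the tertiary C4–OH left free.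
  - NaBH4 with K2CO3 in MeOH–THF (0 to 23 °C) frees the phenoxide first, which loses the C7 acetate readily. Hydride adds to the quinone methide, the other acetates are methanolysed, and the route is rejoined at 34.

**Step 18.**
- *What may go wrong:* α-cleavage and decarbonylation of the excited furanone, quenching of the ketone by the electron-rich arenes, or return of the hydrogen within the biradical.
- *Fallback, from 30 back to 34:* oxygen is delivered to the open face instead of carbon to the hindered one.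
  - Wittig methylenation of 30 (Ph3P=CH2 from Ph3PCH3Br and KN(SiMe3)2, THF, −78 to 0 °C) should give the exocyclic alkene F4.
  - Buffered mCPBA should attack anti to the C3 side chain and give the spiro-epoxide F5, with its oxygen trans to C9.
  - Separately, 1 is silylated (TIPSCl, imidazole) to the aryl bromide F6, which Mg in THF converts into the Grignard reagent F7.
  - CuI-catalysed opening of F5 by F7 at the CH2 terminus should give the tertiary alcohol F8, in which the epoxide CH2 has become C7.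
  - TBAF and NaBH4 in DMSO at 85 °C then remove all silyl groups. They also release C9–OH from what is now an ordinary primary 4-silyloxybenzyl ether, a known protecting-group cleavage, and the route is rejoined at 34.

**Step 12.**
- *What may go wrong:* β-elimination of the A-benzyl alkoxide from the magnesium enolate during the long reaction at ambient temperature, or poor anti and facial selectivity.
- *Fallback, from 21 and 13 back to 30:* C2 is set kinetically and C3 thermodynamically.
  - The boron enolate of 21, preformed with Bu2BOTf and Et3N at −78 °C, should give with 13 the (2S,3S) syn aldol F9, in which C2 is correct and C3 inverted.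
  - The operations of steps 13–17 then lead through the TES ether F10, the acid F11, the silylated diazoketone F12 and the hydroxy diazoketone F13 to the 2,3-cis furanone F14.
  - Catalytic DBU in CH2Cl2 at 0 °C should equilibrate F14 through the enol to the more stable 2,3-trans ketone 30.

**Further compounds**
F1 | step 19 | vanilloyl ketone, C7 = C=O analogue of 34 | COc1cc(C(=O)[C@@]2(O)CO[C@H](c3ccc(O[C@H](CO)[C@H](O)c5ccc(OCc6ccccc6)c(OC)c5)c(OC)c3)[C@H]2CO)ccc1O
F2 | step 19 | C7 carbinol, both C7 epimers | COc1cc(C(O)[C@@]2(O)CO[C@H](c3ccc(O[C@H](CO)[C@H](O)c5ccc(OCc6ccccc6)c(OC)c5)c(OC)c3)[C@H]2CO)ccc1O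
F3 | step 19 | pentaacetate of F2 (C4–OH free) | COc1cc(C(OC(C)=O)[C@@]2(O)CO[C@H](c3ccc(O[C@H](COC(C)=O)[C@H](OC(C)=O)c5ccc(OCc6ccccc6)c(OC)c5)c(OC)c3)[C@H]2COC(C)=O)ccc1OC(C)=O
F4 | step 18 | 4-methylene analogue of 30 | C=C2CO[C@H](c3ccc(O[C@@H]4CO[Si](C(C)(C)C)(C(C)(C)C)O[C@@H]4c5ccc(OCc6ccccc6)c(OC)c5)c(OC)c3)[C@H]2COCc1ccc(O[Si](C(C)C)(C(C)C)C(C)C)c(OC)c1
F5 | step 18 | C4 spiro-epoxide, oxygen trans to C9 | C1O[C@@]12CO[C@H](c3ccc(O[C@@H]4CO[Si](C(C)(C)C)(C(C)(C)C)O[C@@H]4c5ccc(OCc6ccccc6)c(OC)c5)c(OC)c3)[C@H]2COCc7ccc(O[Si](C(C)C)(C(C)C)C(C)C)c(OC)c7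
F6 | step 18 | (4-bromo-2-methoxyphenoxy)triisopropylsilane | COc1cc(Br)ccc1O[Si](C(C)C)(C(C)C)C(C)C
F7 | step 18 | [3-methoxy-4-(triisopropylsilyloxy)phenyl]magnesium bromide | COc1cc([Mg]Br)ccc1O[Si](C(C)C)(C(C)C)C(C)C
F8 | step 18 | tertiary alcohol with C9 O-A-benzyl ether, ring A OTIPS and silylene | COc1cc(C[C@@]2(O)CO[C@H](c3ccc(O[C@@H]4CO[Si](C(C)(C)C)(C(C)(C)C)O[C@@H]4c5ccc(OCc6ccccc6)c(OC)c5)c(OC)c3)[C@H]2COCc7ccc(O[Si](C(C)C)(C(C)C)C(C)C)c(OC)c7)ccc1O[Si](C(C)C)(C(C)C)C(C)C
F9 | step 12 | (2S,3S) syn aldol imide | O[C@H](c3ccc(O[C@@H]4CO[Si](C(C)(C)C)(C(C)(C)C)O[C@@H]4c5ccc(OCc6ccccc6)c(OC)c5)c(OC)c3)[C@@H](C(=O)N7[C@@H](Cc8ccccc8)COC7=O)COCc1ccc(O[Si](C(C)C)(C(C)C)C(C)C)c(OC)c1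
F10 | step 12 | triethylsilyl ether of F9 | CC[Si](CC)(CC)O[C@H](c3ccc(O[C@@H]4CO[Si](C(C)(C)C)(C(C)(C)C)O[C@@H]4c5ccc(OCc6ccccc6)c(OC)c5)c(OC)c3)[C@@H](C(=O)N7[C@@H](Cc8ccccc8)COC7=O)COCc1ccc(O[Si](C(C)C)(C(C)C)C(C)C)c(OC)c1
F11 | step 12 | (2S,3S) acid, C3 epimer of 26 | CC[Si](CC)(CC)O[C@H](c3ccc(O[C@@H]4CO[Si](C(C)(C)C)(C(C)(C)C)O[C@@H]4c5ccc(OCc6ccccc6)c(OC)c5)c(OC)c3)[C@@H](C(=O)O)COCc1ccc(O[Si](C(C)C)(C(C)C)C(C)C)c(OC)c1
F12 | step 12 | C3 epimer of 28 | CC[Si](CC)(CC)O[C@H](c3ccc(O[C@@H]4CO[Si](C(C)(C)C)(C(C)(C)C)O[C@@H]4c5ccc(OCc6ccccc6)c(OC)c5)c(OC)c3)[C@@H](C(=O)C=[N+]=[N-])COCc1ccc(O[Si](C(C)C)(C(C)C)C(C)C)c(OC)c1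
F13 | step 12 | C3 epimer of 29 | O[C@H](c3ccc(O[C@@H]4CO[Si](C(C)(C)C)(C(C)(C)C)O[C@@H]4c5ccc(OCc6ccccc6)c(OC)c5)c(OC)c3)[C@@H](C(=O)C=[N+]=[N-])COCc1ccc(O[Si](C(C)C)(C(C)C)C(C)C)c(OC)c1
F14 | step 12 | (2S,3S) 2,3-cis furanone, C3 epimer of 30 | O=C2CO[C@H](c3ccc(O[C@@H]4CO[Si](C(C)(C)C)(C(C)(C)C)O[C@@H]4c5ccc(OCc6ccccc6)c(OC)c5)c(OC)c3)[C@@H]2COCc1ccc(O[Si](C(C)C)(C(C)C)C(C)C)c(OC)c1
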